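All runs are calculated for substances that don't exist; noise was put on by code.

The first product did not stay: reagent carried it on to bis adduct. So I asked how many turnovers of that loss fitted into each run.

| flask | starting material | reagent | remark | time |
|---|---|---|---|---|
| maple | 0.29 M | 0.19 M | run made earlier |  |
| elm | 0.29 M | 0.27 M | run made earlier |  |
| ash | 0.29 M | 0.70 M | run made earlier |  |
| Saturday's | 0.29 M | 0.150 M |  | 4.0 h |
| Wednesday's | 0.29 M | 0.300 M |  | 4.0 h |
| Friday's | 0.29 M | 0.600 M |  | 4.0 h |

- maple (time / h: first product / %, bis adduct / %, starting material / %): 0.250: 3.7, 0, 89.8; 0.667: 9.0, 1.1, 76.8; 1.33: 13.5, 4.4, 63.6; 2.00: 17.6, 5.3, 53.6; 3.00: 19.0, 10.4, 42.9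
- elm (time / h: first product / %, bis adduct / %, starting material / %): 0.500: 8.5, 0.4, 78.1; 1.00: 15.1, 6.2, 62.4; 1.50: 19.2, 7.5, 53.6; 2.50: 22.1, 15.1, 38.2; 3.00: 23.7, 17.0, 39.5
- ash (time / h: first product / %, bis adduct / %, starting material / %): 0.500: 21.7, 9.9, 56.6; 1.00: 24.2, 24.2, 36.7; 1.50: 24.1, 37.5, 25.3; 2.50: 18.4, 53.7, 14.4; 3.00: 19.1, 60.4, 11.5

(standard deviation of a reading: 1 percentage point)

- in percentages every species weighs as the starting material in it: one self-condensation product counts as two
- on the list of suspects stand: starting material + reagent -> first product; starting material + reagent -> other mono adduct; reagent + first product -> bis adduct; reagent + other mono adduct -> bis adduct; 2 starting material -> self-condensation product; first product -> over-reaction product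
- the share counts what is present at the end, not what went on to other products
- "hardly changes" means that all values lie within two and a half points (for a concentration: within two and a half percent of the largest)

* share of first product in all that became first product or bis adduct for Saturday's, Wednesday's, Friday's, in this order
* the course of these numbers from the first flask to the last (hardly changes / rises all the way / rises, then falls / falls all the way / falls, then rises)

I read the loss from the ash run. Bis adduct rose from 9.9 % to 37.5 % between 0.500 h and 1.50 h, with 24.2 % of first product standing at mid-interval. Dividing that rise by the time, the first product and the reagent charge gave an apparent second-order constant κ. With the reagent held at its charge, κ times that charge acts as a pseudo-first-order constant. The rise also holds what the other mono adduct fed in.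

κ = 1.63 L mol⁻¹ h⁻¹

I then defined the turnover number n = κ·c·t, the lifetimes of first product that fit into time t at reagent charge c.

Saturday's n = 0.978; Wednesday's n = 1.96; Friday's n = 3.91

For a steady feed and this loss, the share left is S = (1 − e^(−n))/n.

Saturday's S = 63.8 %; Wednesday's S = 43.9 %; Friday's S = 25.1 %

Was one number enough? The elm run at 2.50 h and the ash run at 1.00 h had nearly equal n, 1.10 and 1.14. Yet their shares were 59.4 % and 50.0 %, the elm share being higher. Counting one reagent per first product and two per bis adduct, elm had used 56.2 % of its charge and ash 30.1 %. So n overstated the small charges, and I expected Saturday's above S and Friday's below it.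

The forecast gave 68 %, 49 % and 26 %, each above mine, with a course that falls all the way, and said “The share falls steadily.”

The flasks gave 67.9 %, 47.7 % and 22.3 %: the share falls all the way.

    starting material + reagent → first product (k = 1.10 L mol⁻¹ h⁻¹)
    starting material + reagent → other mono adduct (k = 0.510 L mol⁻¹ h⁻¹)
    reagent + first product → bis adduct (k = 1.50 L mol⁻¹ h⁻¹)
    reagent + other mono adduct → bis adduct (k = 2.60 L mol⁻¹ h⁻¹)
    2 starting material → self-condensation product (k = 0.270 L mol⁻¹ h⁻¹)
    first product → over-reaction product (k = 7.90 × 10⁻⁵ h⁻¹)

Saturday's stood above S and Friday's below it. Friday's, with n at 3.91, shows the main reason for the low share: with the step from reagent and first product to bis adduct taken away, the share stood at 70.9 % instead of 22.3 %. Saturday's, with n at 0.978, lost less to the same step: without it, the share stood at 85.9 % instead of 67.9 %.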